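Ring atoms are numbered C1 (CMeCl), C2, C3 (CMeBr), C4 (CH carrying the C7=C8 chlorovinyl arm), C5 and C6 (CHBr). C3 carries a methyl group and its neighbour C4 an alkenyl arm, which is the methylidene/vinyl pair an Alder-ene reaction leaves behind, and every halogenated carbon (C1, C3, C6, C8) is an alkene carbon once the halogens are removed. The route therefore rests on the C3–C4 disconnection: one enantioselective rhodium-catalysed cycloisomerisation closes the six-membered ring, sets C4 and delivers all three alkenes of a C10 triene. Its substrate is an acyclic dienyne having a terminal alkyne, a Z-trisubstituted tether alkene and a Z-propenyl end; five selective steps then place the four halogens.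

Key step: step 8

Remark: the ring numbering above is used from compound 11 on (in 11, C3 is the internal alkyne carbon, C4=C7 the propenyl alkene and C8 its methyl group).
Assumption: the (S)-BINAP complex is taken to give the (4S) ring; should the sense of induction be the opposite, (R)-BINAP is used with no other change.

Step 1
Reactants: 1 pent-3-yn-1-ol
Product: 2 (Z)-pent-3-en-1-ol
Conditions: H2 (1 atm), Pd/CaCO3 poisoned with Pb(OAc)2, quinoline, Et2O, 20 °C
Reagents that add atoms: none
Why: Lindlar semihydrogenation delivers both hydrogens from the catalyst surface to one face of the alkyne, so the Z-alkene should form and the reduction should stop there.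

Step 2
Reactants: 2 (Z)-pent-3-en-1-ol
Product: 3 (Z)-5-iodopent-2-ene
Conditions: I2, PPh3, imidazole, CH2Cl2, 0 → 20 °C
Reagents that add atoms: iodine, II
Why: Appel-type iodination, in which the alkoxyphosphonium ion is displaced by iodide in an SN2 step at the primary carbon, leaves the remote Z-alkene untouched.

Step 3
Reactants: 3 (Z)-5-iodopent-2-ene
Product: 4 [(Z)-pent-3-en-1-yl]triphenylphosphonium iodide
Conditions: PPh3, MeCN, 80 °C
Reagents that add atoms: triphenylphosphine, c1ccc(cc1)P(c1ccccc1)c1ccccc1
Why: SN2 quaternisation of the phosphine by a primary iodide is the standard way to a homoallylic Wittig salt.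

Step 4
Reactants: 4 [(Z)-pent-3-en-1-yl]triphenylphosphonium iodide; 5 1-[(tert-butyldimethylsilyl)oxy]propan-2-one
Product: 7 tert-butyl(dimethyl){[(2Z,5Z)-2-methylhepta-2,5-dien-1-yl]oxy}silane, via phosphorus ylide 6 (not isolated)
Conditions: KN(SiMe3)2, THF, −78 → 0 °C; then 5, −78 → 20 °C
Reagents that add atoms: none
Why: Wittig olefination of an α-silyloxy ketone by a non-stabilised ylide under lithium-free conditions is known to favour the Z-trisubstituted allylic ether (OCH2 cis to the ylide chain) through the kinetic oxaphosphetane, which sets the tether geometry, and the Z-alkene of the ylide is not affected.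

Step 5
Reactants: 7 tert-butyl(dimethyl){[(2Z,5Z)-2-methylhepta-2,5-dien-1-yl]oxy}silane
Product: 8 (2Z,5Z)-2-methylhepta-2,5-dien-1-ol
Conditions: Bu4NF, THF, 0 °C
Reagents that add atoms: none
Why: fluoride-induced silyl ether cleavage, driven by the strong Si–F bond, frees the allylic alcohol without touching either alkene.

Step 6
Reactants: 8 (2Z,5Z)-2-methylhepta-2,5-dien-1-ol
Product: 9 (2Z,5Z)-1-chloro-2-methylhepta-2,5-diene
Conditions: NCS, Me2S, CH2Cl2, −20 → 0 °C
Reagents that add atoms: N-chlorosuccinimide, O=C1CCC(=O)N1Cl
Why: Corey–Kim chlorination displaces the alkoxysulfonium group by chloride in an SN2 step at the primary allylic carbon under neutral conditions, so neither allylic transposition nor Z to E isomerisation is expected.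

Step 7
Reactants: 9 (2Z,5Z)-1-chloro-2-methylhepta-2,5-diene; 10 ethynylmagnesium bromide
Product: 11 (4Z,7Z)-4-methylnona-4,7-dien-1-yne
Conditions: HC≡CMgBr (3 equiv), CuCl (10 mol %), THF, 20 → 50 °C
Reagents that add atoms: none
Why: copper-catalysed alkynyl–allyl coupling substitutes the primary allylic chloride at its unhindered CH2 (SN2), giving the 1,4-enyne with both Z-alkenes intact and avoiding any base-sensitive β,γ-unsaturated aldehyde.

Step 8
Reactants: 11 (4Z,7Z)-4-methylnona-4,7-dien-1-yne
Product: 12 (4S)-4-ethenyl-1-methyl-5-methylidenecyclohex-1-ene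
Conditions: [Rh((S)-BINAP)]SbF6 (10 mol %; from [Rh(cod)Cl]2, (S)-BINAP, AgSbF6, H2 then Ar), ClCH2CH2Cl (0.02 M), 25 → 60 °C
Reagents that add atoms: none
Why: Proposed new method: cationic monovalent rhodium binds the alkyne and the Z-propenyl alkene and couples them by oxidative cyclometallation to a trivalent rhodacyclopentene (this forms C3–C4), syn β-hydride elimination from the C8 methyl then gives the vinyl group, and C–H reductive elimination puts that hydrogen on the former alkyne terminus as the C3 methylidene. The closest known reactions are the rhodium–BINAP Alder-ene cycloisomerisation of 1,6-enynes, which accepts terminal alkynes when the cationic catalyst is free of diene ligands, and the racemic palladium-catalysed Alder-ene closure of 1,7-enynes; an enantioselective all-carbon 1,7-enyne case has not been shown. The one carbocycle closes 6-exo-dig at the alkyne and 6-exo-trig at the alkene. C4 is the only new stereocentre and is set by the chiral bisphosphine, which selects the enantioface of the Z-alkene during cyclometallation. The step needs six-ring closure to beat alkyne oligomerisation and needs hydrogen to leave from C8 only: the Z-trisubstituted tether alkene (later C1=C6) holds the reacting ends on one side and cannot insert itself, since that would give a three- or four-membered ring, while the C4–H bond lies inside the metallacycle and cannot reach a syn arrangement with rhodium.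

Step 9
Reactants: 12 (4S)-4-ethenyl-1-methyl-5-methylidenecyclohex-1-ene; 13 (E)-1,2-dichloroethene
Product: 14 (4S)-4-[(E)-2-chloroethenyl]-1-methyl-5-methylidenecyclohex-1-ene
Conditions: Mo(NC6F5)(CHCMe2Ph)(2,5-Me2C4H2N)(O-2,6-(2,4,6-i-Pr3C6H2)2C6H3) (5 mol %), 13 (8 equiv), benzene, 22 °C
Reagents that add atoms: none
Why: molybdenum-alkylidene cross-metathesis with an E-1,2-dihaloethene is kinetically E-selective because the trans relationship of the reagent is carried through the metallacyclobutane, and only the monosubstituted vinyl group is open to the catalyst, the 1,1-disubstituted and trisubstituted alkenes being too hindered.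

Step 10
Reactants: 14 (4S)-4-[(E)-2-chloroethenyl]-1-methyl-5-methylidenecyclohex-1-ene
Product: 15 (1S,4S,6R)-4-[(E)-2-chloroethenyl]-1-methyl-3-methylidene-7-oxabicyclo[4.1.0]heptane
Conditions: D-fructose-derived Shi ketone (0.3 equiv), KHSO5 (as 2KHSO5·KHSO4·K2SO4, 1.4 equiv), K2CO3, Bu4NHSO4, MeCN–CH2(OMe)2–aqueous Na2B4O7 buffer (pH 10.5), 0 °C
Reagents that add atoms: potassium peroxymonosulfate, [K+].[O-]S(=O)(=O)OO
Why: Shi epoxidation by the chiral dioxirane attacks the most electron-rich, trisubstituted C1=C6 alkene through a spiro transition state, and this reagent control (C4 alone gives no useful bias in such 4-substituted 1-methylcyclohexenes) should place oxygen on the face anti to the C4 side chain, setting C1 and C6, while the methylidene and chlorovinyl groups are poor substrates for this catalyst.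

Step 11
Reactants: 15 (1S,4S,6R)-4-[(E)-2-chloroethenyl]-1-methyl-3-methylidene-7-oxabicyclo[4.1.0]heptane
Product: 16 (1R,2R,5S)-2-chloro-5-[(E)-2-chloroethenyl]-2-methyl-4-methylidenecyclohexan-1-ol
Conditions: HCl (1.1 equiv, 2 M in Et2O), CH2Cl2, −78 → −40 °C
Reagents that add atoms: hydrogen chloride, Cl
Why: in this acid-promoted epoxide opening chloride attacks the tertiary carbon C1 (Markovnikov) with inversion and trans-diaxially (Fürst–Plattner) from the conformer that keeps the C4 side chain equatorial, so electronic and conformational preferences agree, C1 ends with chlorine anti to the C6 hydroxyl, and C6 keeps its configuration.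

Step 12
Reactants: 16 (1R,2R,5S)-2-chloro-5-[(E)-2-chloroethenyl]-2-methyl-4-methylidenecyclohexan-1-ol
Product: 18 (1R,2S,4S)-2-bromo-1-chloro-4-[(E)-2-chloroethenyl]-1-methyl-5-methylidenecyclohexane, via C6 triflate 17 (not isolated)
Conditions: Tf2O, 2,6-lutidine, CH2Cl2, −78 → −30 °C; then Bu4NBr, −30 → 10 °C
Reagents that add atoms: tetrabutylammonium bromide, CCCC[N+](CCCC)(CCCC)CCCC.[Br-]
Why: sulfonate displacement by soluble bromide is an SN2 step with inversion at C6, which turns the anti chlorohydrin into the cis C1-chloride/C6-bromide pair, and low temperature in a non-ionising medium is chosen to keep chlorine participation and E2 loss of triflate behind direct substitution.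

Step 13
Reactants: 18 (1R,2S,4S)-2-bromo-1-chloro-4-[(E)-2-chloroethenyl]-1-methyl-5-methylidenecyclohexane
Product: 19 (1R,2S,4S,5R)-1,4-dibromo-5-chloro-2-[(E)-2-chloroethenyl]-1,5-dimethylcyclohexane (CNP0257204.1)
Conditions: Co(acac)2 (0.3 equiv), t-BuOOH (0.3 equiv), Et3SiH, TsBr, n-PrOH, 20 °C
Reagents that add atoms: 4-methylbenzenesulfonyl bromide, Cc1ccc(cc1)S(=O)(=O)Br
Why: in this metal-hydride hydrogen-atom-transfer hydrobromination (Mukaiyama type) a cobalt hydride gives hydrogen to the CH2 terminus and the tertiary C3 radical should take bromine from TsBr on the equatorial face, because the axial C1 chlorine shields the axial face, which sets C3 with bromine trans to the C4 side chain, while the 1,2-disubstituted chloroalkene and the alkyl halides should stay inert.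

Compound list
1 | pent-3-yn-1-ol | CC#CCCO | starting material
2 | (Z)-pent-3-en-1-ol | C/C=C\CCO | intermediate
3 | (Z)-5-iodopent-2-ene | C/C=C\CCI | intermediate
4 | [(Z)-pent-3-en-1-yl]triphenylphosphonium iodide | C/C=C\CC[P+](c1ccccc1)(c1ccccc1)c1ccccc1.[I-] | intermediate
5 | 1-[(tert-butyldimethylsilyl)oxy]propan-2-one | CC(=O)CO[Si](C)(C)C(C)(C)C | starting material
6 | [(Z)-pent-3-en-1-ylidene]triphenylphosphorane (ylide, not isolated) | C/C=C\CC=P(c1ccccc1)(c1ccccc1)c1ccccc1 | intermediate
7 | tert-butyl(dimethyl){[(2Z,5Z)-2-methylhepta-2,5-dien-1-yl]oxy}silane | C/C=C\C/C=C(C)\CO[Si](C)(C)C(C)(C)C | intermediate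
8 | (2Z,5Z)-2-methylhepta-2,5-dien-1-ol | C/C=C\C/C=C(C)\CO | intermediate
9 | (2Z,5Z)-1-chloro-2-methylhepta-2,5-diene | C/C=C\C/C=C(C)\CCl | intermediate
10 | ethynylmagnesium bromide | C#C[Mg]Br | starting material
11 | (4Z,7Z)-4-methylnona-4,7-dien-1-yne | C#CC/C(C)=C\C/C=C\C | intermediate
12 | (4S)-4-ethenyl-1-methyl-5-methylidenecyclohex-1-ene | CC1=CC[C@@H](C=C)C(=C)C1 | intermediate
13 | (E)-1,2-dichloroethene | Cl/C=C/Cl | starting material
14 | (4S)-4-[(E)-2-chloroethenyl]-1-methyl-5-methylidenecyclohex-1-ene | CC1=CC[C@@H](/C=C/Cl)C(=C)C1 | intermediate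
15 | (1S,4S,6R)-4-[(E)-2-chloroethenyl]-1-methyl-3-methylidene-7-oxabicyclo[4.1.0]heptane | C[C@]12CC(=C)[C@H](/C=C/Cl)C[C@H]1O2 | intermediate
16 | (1R,2R,5S)-2-chloro-5-[(E)-2-chloroethenyl]-2-methyl-4-methylidenecyclohexan-1-ol | C[C@@]1(Cl)CC(=C)[C@H](/C=C/Cl)C[C@H]1O | intermediate
17 | (1R,2R,5S)-2-chloro-5-[(E)-2-chloroethenyl]-2-methyl-4-methylidenecyclohexyl trifluoromethanesulfonate (not isolated) | C[C@@]1(Cl)CC(=C)[C@H](/C=C/Cl)C[C@H]1OS(=O)(=O)C(F)(F)F | intermediate
18 | (1R,2S,4S)-2-bromo-1-chloro-4-[(E)-2-chloroethenyl]-1-methyl-5-methylidenecyclohexane | C[C@@]1(Cl)CC(=C)[C@H](/C=C/Cl)C[C@@H]1Br | intermediate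
19 | (1R,2S,4S,5R)-1,4-dibromo-5-chloro-2-[(E)-2-chloroethenyl]-1,5-dimethylcyclohexane | C[C@@]1(Cl)C[C@@](C)(Br)[C@H](/C=C/Cl)C[C@@H]1Br | target

Total step count: 13. Longest linear sequence: 13 steps (1 → 19); compounds 5, 10 and 13 are purchased.

Steps most likely to fail

Step 8 (new method). The cyclometallation to a six-membered carbocycle may be too slow, so that alkyne oligomerisation, binding of the diene product to rhodium or poor enantioface discrimination takes over. The fallback uses known chemistry and sets out from 11. Racemic Alder-ene cycloisomerisation under Pd(OAc)2/PPh3 in benzene at 60 °C, an established closure of 1,7-enynes, should give rac-4-ethenyl-1-methyl-5-methylidenecyclohex-1-ene F1. Cross-metathesis as in step 9 should give rac-4-[(E)-2-chloroethenyl]-1-methyl-5-methylidenecyclohex-1-ene F2. The reagent-controlled epoxidation of step 10 then acts as a divergent reaction on the racemate: the (S)-enantiomer should give 15 and the (R)-enantiomer the C4-epimeric epoxide (1S,4R,6R)-4-[(E)-2-chloroethenyl]-1-methyl-3-methylidene-7-oxabicyclo[4.1.0]heptane F3, which is removed by chromatography, if necessary after step 11 at the chlorohydrin stage. The route resumes at 15, whose absolute configuration then comes from the epoxidation catalyst.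

Step 12. Ionisation of the triflate assisted by the anti-periplanar C1 chlorine, or anti elimination toward C5, may outrun backside attack at the neopentyl-like C6, which would give retention, halogen migration or an alkene. The fallback bypasses epoxide, chlorohydrin and sulfonate and sets out from 14. Markovnikov anti addition of PhSeCl (CH2Cl2, −78 °C) should go through the seleniranium ion on the face anti to the side chain, opened trans-diaxially by chloride at C1, and give {[(1R,2R,5S)-2-chloro-5-[(E)-2-chloroethenyl]-2-methyl-4-methylidenecyclohexyl]selanyl}benzene F4. One equivalent of Br2 at −78 °C oxidises selenium to the tetravalent dibromide, and bromide then displaces the C6–Se bond with inversion (oxidative halodeselenation). This comes back to the route at 18.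

Step 13. Bromine transfer to the planar C3 radical may show poor facial selectivity, or reversible hydrogen-atom transfer may move the alkene into the ring before the radical is trapped. The fallback changes the mechanism from radical to polar and sets out from 18: Markovnikov addition of HBr generated from Me3SiBr and MeOH in CH2Cl2 at −78 °C, in which bromide captures the tertiary C3 cation from the face away from the axial C1 chlorine. It comes back at 19 and makes no new compound.

Further compounds
F1 | step 8 | rac-4-ethenyl-1-methyl-5-methylidenecyclohex-1-ene | CC1=CCC(C=C)C(=C)C1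
F2 | step 8 | rac-4-[(E)-2-chloroethenyl]-1-methyl-5-methylidenecyclohex-1-ene | CC1=CCC(/C=C/Cl)C(=C)C1
F3 | step 8 | (1S,4R,6R)-4-[(E)-2-chloroethenyl]-1-methyl-3-methylidene-7-oxabicyclo[4.1.0]heptane | C[C@]12CC(=C)[C@@H](/C=C/Cl)C[C@H]1O2
F4 | step 12 | {[(1R,2R,5S)-2-chloro-5-[(E)-2-chloroethenyl]-2-methyl-4-methylidenecyclohexyl]selanyl}benzene | C[C@@]1(Cl)CC(=C)[C@H](/C=C/Cl)C[C@H]1[Se]c1ccccc1
F0 | step 13 | none | none
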